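**Retrosynthetic overview**
1. Glycybenzofuran 11 comes from its bis-MOM ether 10 by acidolysis; the furan is opened at the O1–C7a bond to give the α-(4-hydroxyphenyl) ketone 8 (oxidative dearomatization, enol oxa-Michael addition, rearomatization).
2. Ketone 8 is cut at the C3–C3a bond into the ring B propiophenone 5 and aryl bromide 6 (palladium-catalysed enolate arylation).
3. Ketone 5 comes from flopropione 1 by C-prenylation, chelation-controlled bis-MOM protection and O-methylation.
4. Ring order: rings A and B are bought as benzene rings; the furan is the only ring built and it closes last, through its C–O bond.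

Assumption: the target has no stereocentre, no stereogenic double bond and no configurationally stable axis, so it is one achiral compound and needs no enantiocontrol; the α-stereocentre in 7, 8 and 9 is racemic and is erased in step 5.

Step 1
Reactants: 1 flopropione [1-(2,4,6-trihydroxyphenyl)propan-1-one]; 2 prenyl bromide (1-bromo-3-methylbut-2-ene)
Product: 3 1-[2,4,6-trihydroxy-3-(3-methylbut-2-en-1-yl)phenyl]propan-1-one
Conditions: 2 (1.0 equiv, slow addition), DBU (1.1 equiv), THF, 0 °C → rt
Reagents that add atoms: none
Why: C-alkylation of the ambident acylphloroglucinol phenoxide (Friedel–Crafts-type C-prenylation); the two free ring positions of 1 are equivalent, so only one mono-C-prenyl isomer can form, and no stereocentre is created.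

Step 2
Reactants: 3 1-[2,4,6-trihydroxy-3-(3-methylbut-2-en-1-yl)phenyl]propan-1-one
Product: 4 1-[2-hydroxy-4,6-bis(methoxymethoxy)-3-(3-methylbut-2-en-1-yl)phenyl]propan-1-one
Conditions: MOMCl (2.3 equiv), K2CO3, acetone, reflux
Reagents that add atoms: chloromethyl methyl ether (MOMCl), COCCl
Why: Williamson-type MOM ether formation; the para hydroxyl reacts first, then the less hindered of the two carbonyl-chelated hydroxyls, and the last one, hydrogen-bonded to the ketone and flanked by the prenyl group, stays free.

Step 3
Reactants: 4 1-[2-hydroxy-4,6-bis(methoxymethoxy)-3-(3-methylbut-2-en-1-yl)phenyl]propan-1-one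
Product: 5 1-[2-methoxy-4,6-bis(methoxymethoxy)-3-(3-methylbut-2-en-1-yl)phenyl]propan-1-one
Conditions: MeI (3 equiv), K2CO3, DMF, 40 °C
Reagents that add atoms: iodomethane (MeI), CI
Why: Williamson O-methylation of the one remaining phenol with a small electrophile in a dipolar solvent; K2CO3 is too weak to enolise the ketone, so there is no C-methylation.

Step 4
Reactants: 5 1-[2-methoxy-4,6-bis(methoxymethoxy)-3-(3-methylbut-2-en-1-yl)phenyl]propan-1-one; 6 (4-bromophenoxy)(tert-butyl)dimethylsilane
Product: 8 2-(4-hydroxyphenyl)-1-[2-methoxy-4,6-bis(methoxymethoxy)-3-(3-methylbut-2-en-1-yl)phenyl]propan-1-one, via silyl ether 7 (not isolated)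
Conditions: Pd2(dba)3 (1.5 mol %), XPhos (3.6 mol %), NaOtBu (2.2 equiv), toluene, 80 °C; then MeOH, rt; aq. NH4Cl work-up
Reagents that add atoms: none
Why: Buchwald–Hartwig–Miura palladium-catalysed α-arylation of the ketone sodium enolate (oxidative addition of 6 to zerovalent palladium, enolate transfer, C–C reductive elimination) stops at mono-arylation because the product α-carbon is tertiary; the methoxide formed on adding MeOH then cleaves the aryl silyl ether, and the new α-stereocentre is formed racemic and erased in step 5.

Step 5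
Reactants: 8 2-(4-hydroxyphenyl)-1-[2-methoxy-4,6-bis(methoxymethoxy)-3-(3-methylbut-2-en-1-yl)phenyl]propan-1-one
Product: 11 glycybenzofuran [4-(6-hydroxy-3-methyl-1-benzofuran-2-yl)-5-methoxy-6-(3-methylbut-2-en-1-yl)benzene-1,3-diol], via quinol methyl ether 9 (not isolated), via bis-MOM benzofuran 10 (not isolated)
Conditions: PhI(OAc)2 (1.0 equiv), MeOH, 0 °C; then 3 M HCl in MeOH, 0 → 40 °C
Reagents that add atoms: none
Why: Proposed new method: PhI(OAc)2 oxidises the free para-substituted phenol and methanol is captured at the ipso carbon to give quinol ether 9 (standard hypervalent-iodine oxidative dearomatization), which turns the ring carbon ortho to the side chain and meta to the phenol oxygen into a dienone β-carbon; on acidification the ketone enolises and the enol oxygen closes onto that carbon in a Baldwin-allowed 5-exo-trig oxa-Michael addition (C-attack would need a three-membered ring, and the two β-carbons are equivalent), the resulting allylic methyl ether is a vinylogous ketal that ionises and loses methanol, tautomerisation restores the phenol as 6-hydroxybenzofuran 10, and the same acid then removes both MOM acetals; the closest known reaction types are the oxa-Michael ring closure of para-quinols carrying a 2-hydroxyethyl chain and dearomatization/Michael/rearomatization sequences for meta-functionalisation of phenols, but to my knowledge an enol oxygen has not been used in this way to make a benzofuran from an α-(4-hydroxyaryl) ketone; no stereocentre remains.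

**Compound list**
1 | flopropione, 1-(2,4,6-trihydroxyphenyl)propan-1-one | CCC(=O)c1c(O)cc(O)cc1O | starting material
2 | prenyl bromide, 1-bromo-3-methylbut-2-ene | CC(C)=CCBr | starting material
3 | 1-[2,4,6-trihydroxy-3-(3-methylbut-2-en-1-yl)phenyl]propan-1-one | CCC(=O)c1c(O)c(CC=C(C)C)c(O)cc1O | intermediate
4 | 1-[2-hydroxy-4,6-bis(methoxymethoxy)-3-(3-methylbut-2-en-1-yl)phenyl]propan-1-one | CCC(=O)c1c(O)c(CC=C(C)C)c(OCOC)cc1OCOC | intermediate
5 | 1-[2-methoxy-4,6-bis(methoxymethoxy)-3-(3-methylbut-2-en-1-yl)phenyl]propan-1-one | CCC(=O)c1c(OC)c(CC=C(C)C)c(OCOC)cc1OCOC | intermediate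
6 | (4-bromophenoxy)(tert-butyl)dimethylsilane | CC(C)(C)[Si](C)(C)Oc1ccc(Br)cc1 | starting material
7 | 2-{4-[tert-butyl(dimethyl)silyloxy]phenyl}-1-[2-methoxy-4,6-bis(methoxymethoxy)-3-(3-methylbut-2-en-1-yl)phenyl]propan-1-one, racemic | CC(C(=O)c1c(OC)c(CC=C(C)C)c(OCOC)cc1OCOC)c1ccc(O[Si](C)(C)C(C)(C)C)cc1 | intermediate (not isolated)
8 | 2-(4-hydroxyphenyl)-1-[2-methoxy-4,6-bis(methoxymethoxy)-3-(3-methylbut-2-en-1-yl)phenyl]propan-1-one, racemic | CC(C(=O)c1c(OC)c(CC=C(C)C)c(OCOC)cc1OCOC)c1ccc(O)cc1 | intermediate
9 | 4-methoxy-4-{1-[2-methoxy-4,6-bis(methoxymethoxy)-3-(3-methylbut-2-en-1-yl)phenyl]-1-oxopropan-2-yl}cyclohexa-2,5-dien-1-one, racemic | CC(C(=O)c1c(OC)c(CC=C(C)C)c(OCOC)cc1OCOC)C1(OC)C=CC(=O)C=C1 | intermediate (not isolated)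
10 | 2-[2-methoxy-4,6-bis(methoxymethoxy)-3-(3-methylbut-2-en-1-yl)phenyl]-3-methyl-1-benzofuran-6-ol | COc1c(CC=C(C)C)c(OCOC)cc(OCOC)c1-c1oc2cc(O)ccc2c1C | intermediate (not isolated)
11 | glycybenzofuran, 4-(6-hydroxy-3-methyl-1-benzofuran-2-yl)-5-methoxy-6-(3-methylbut-2-en-1-yl)benzene-1,3-diol (achiral) | COc1c(CC=C(C)C)c(O)cc(O)c1-c1oc2cc(O)ccc2c1C | target

**Totals**
Total step count: 5. Longest linear sequence: 5 steps (1 → 3 → 4 → 5 → 8 → 11).

**Three steps most likely to fail**

Step 5 (the proposed new reaction). The risks are: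
- loss of the acidic benzylic proton at the phenoxonium stage, giving a quinone methide or α-aryl enone instead of 9;
- slow enolisation of the hindered ketone, letting ortho-methoxylation of the dienone compete;
- acid-induced chroman formation from the prenyl group once the MOM groups are off.

Fallback with known chemistry: it sets out from 5 and comes back at 11. Commercial 4-bromoresorcinol is protected (MOMCl, K2CO3, acetone) as 1-bromo-2,4-bis(methoxymethoxy)benzene F4. Palladium-catalysed enolate arylation of 5 with it (Pd2(dba)3, XPhos, NaOtBu, toluene, 80 °C) gives 2-[2,4-bis(methoxymethoxy)phenyl]-1-[2-methoxy-4,6-bis(methoxymethoxy)-3-(3-methylbut-2-en-1-yl)phenyl]propan-1-one F5. Treatment with 3 M HCl in MeOH removes all four MOM groups; the freed ortho-hydroxyl adds to the ketone and the hemiketal dehydrates (classical cyclodehydration of an α-(2-hydroxyaryl) ketone), giving 11 directly.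

Step 1 (C-prenylation). The risks are O-prenylation, di-prenylation and dearomatised geminal products, which typically hold the yield near 40–50 %. The assumed selectivity of step 2 also rests on this intermediate. The fallback sets out from 1 and comes back at 4, and it fixes by construction which hydroxyl stays free. Compound 1 is first bis-protected (MOMCl, K2CO3, acetone) to 1-[2-hydroxy-4,6-bis(methoxymethoxy)phenyl]propan-1-one F1. The chelated phenol is O-alkylated with tert-butyl 2-methylbut-3-en-2-yl carbonate and Pd(PPh3)4 in THF at 0 °C to give the tertiary allyl ether 1-[2-(2-methylbut-3-en-2-yloxy)-4,6-bis(methoxymethoxy)phenyl]propan-1-one F2. Heating in toluene at 110 °C brings about an aromatic Claisen rearrangement into the only free ortho position, with allyl inversion, to give 4.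

Step 4 (enolate arylation). The risks are the hindered di-ortho-substituted aryl ketone, premature cleavage of the silyl ether by NaOtBu (which deactivates 6 as a phenoxide), and base-induced migration of the prenyl double bond. The fallback sets out from 5 and comes back at 7, and it avoids strong base in the coupling. Ketone 5 is converted (LiN(SiMe3)2, Me3SiCl, THF, −78 °C) into its enol ether, (Z)-{1-[2-methoxy-4,6-bis(methoxymethoxy)-3-(3-methylbut-2-en-1-yl)phenyl]prop-1-en-1-yl}oxy(trimethyl)silane F3. This is coupled with 6 under neutral fluoride-promoted palladium catalysis (Pd(OAc)2, P(t-Bu)3, Bu3SnF, toluene, 80 °C) to give 7, which is desilylated to 8 with K2CO3 in MeOH as in the second stage of step 4.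

**Further compounds**
F1 | step 1 | 1-[2-hydroxy-4,6-bis(methoxymethoxy)phenyl]propan-1-one | CCC(=O)c1c(O)cc(OCOC)cc1OCOC
F2 | step 1 | 1-[2-(2-methylbut-3-en-2-yloxy)-4,6-bis(methoxymethoxy)phenyl]propan-1-one | CCC(=O)c1c(OC(C)(C)C=C)cc(OCOC)cc1OCOC
F3 | step 4 | (Z)-{1-[2-methoxy-4,6-bis(methoxymethoxy)-3-(3-methylbut-2-en-1-yl)phenyl]prop-1-en-1-yl}oxy(trimethyl)silane | C/C=C(\O[Si](C)(C)C)c1c(OC)c(CC=C(C)C)c(OCOC)cc1OCOC
F4 | step 5 | 1-bromo-2,4-bis(methoxymethoxy)benzene | COCOc1ccc(Br)c(OCOC)c1
F5 | step 5 | 2-[2,4-bis(methoxymethoxy)phenyl]-1-[2-methoxy-4,6-bis(methoxymethoxy)-3-(3-methylbut-2-en-1-yl)phenyl]propan-1-one, racemic | CC(C(=O)c1c(OC)c(CC=C(C)C)c(OCOC)cc1OCOC)c1ccc(OCOC)cc1OCOC
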